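Ring B comes from (S)-carvone: its C5 is the target's C5 and its isopropenyl carbon is C4. The whole plan rests on breaking the C3–C4 bond of ring A. The feature exploited is the quaternary C4, which carries a methyl group and the C18 hydroxymethyl arm beside the C3 carbinol: a 2-methyloxirane on C5 is opened by Cp2TiCl to the tertiary C4 radical, which closes ring A on an aldehyde at C3. One operation thus delivers the C3–C4 bond, ring A, both ring-A stereocentres and the two oxygen functions. The precursor is a carvone-derived cyclohexenone whose quaternary C10 carries a methyl group and a 3-oxopropyl chain trans to the oxirane-bearing C5 substituent.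

Key step: step 6

Remark: labdane numbering is used for the bicyclic compounds (C17 = methyl on C8, C18 = oxygenated carbon on C4, C19 = methyl on C4, C20 = methyl on C10, C11–C16 = side chain); a species made by one reagent and consumed by a second reagent in the same flask is numbered as a non-isolated intermediate, whereas radicals and metal alkoxides awaiting work-up are treated as mechanism.

Step 1
Reactants: 1 (S)-carvone; 2 iodomethane
Product: 4 (5S)-2,6-dimethyl-5-(prop-1-en-2-yl)cyclohex-2-en-1-one (mixture of C6 epimers), via lithium dienolate 3 (not isolated)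
Conditions: LiN(iPr)2, THF, −78 °C; then MeI, −78 → 0 °C
Reagents that add atoms: iodomethane, CI
Why: Kinetic deprotonation at the only enolisable α′ position (C6) and C-methylation of the cross-conjugated enolate (enolate alkylation); the C6 epimer mixture is harmless because this centre is enolised again in step 2.

Step 2
Reactants: 4 (5S)-2,6-dimethyl-5-(prop-1-en-2-yl)cyclohex-2-en-1-one; 5 allyl bromide
Product: 7 (5R,6R)-2,6-dimethyl-5-(prop-1-en-2-yl)-6-(prop-2-en-1-yl)cyclohex-2-en-1-one, via lithium enolate 6 (not isolated)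
Conditions: LiN(iPr)2, THF, −78 → 0 °C; then allyl bromide, −78 °C → rt
Reagents that add atoms: allyl bromide, C=CCBr
Why: Enolate alkylation in which the reactive allylic halide attacks the tetrasubstituted enolate carbon on the face opposite the neighbouring isopropenyl group, which should set the future C10 quaternary centre with the three-carbon arm trans to the future C4 and the methyl group cis to it.

Step 3
Reactants: 7 (5R,6R)-2,6-dimethyl-5-(prop-1-en-2-yl)-6-(prop-2-en-1-yl)cyclohex-2-en-1-one
Product: 9 (5R,6R)-6-(3-hydroxypropyl)-2,6-dimethyl-5-(prop-1-en-2-yl)cyclohex-2-en-1-one, via trialkylborane 8 (not isolated)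
Conditions: (Sia)2BH [from BH3·SMe2, 2-methylbut-2-ene], THF, 0 °C; then NaBO3·4H2O, H2O, 0 °C → rt
Reagents that add atoms: sodium perborate tetrahydrate, [Na+].[Na+].O[B-]1(O)OO[B-](O)(O)OO1.O.O.O.O.O.O
Why: Anti-Markovnikov hydroboration–oxidation with a bulky dialkylborane, which should discriminate the unhindered monosubstituted allyl terminus from the hindered 1,1-disubstituted isopropenyl group and from the conjugated, doubly flanked ketone, while perborate avoids the strongly alkaline peroxide that would epoxidise the enone.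

Step 4
Reactants: 9 (5R,6R)-6-(3-hydroxypropyl)-2,6-dimethyl-5-(prop-1-en-2-yl)cyclohex-2-en-1-one
Product: 10 (5S,6R)-6-(3-hydroxypropyl)-2,6-dimethyl-5-(2-methyloxiran-2-yl)cyclohex-2-en-1-one (both oxirane epimers)
Conditions: mCPBA, NaHCO3, CH2Cl2, 0 °C
Reagents that add atoms: 3-chloroperoxybenzoic acid, OOC(=O)c1cccc(Cl)c1
Why: Prilezhaev epoxidation, in which the electrophilic peracid takes the electron-rich 1,1-disubstituted alkene and leaves the electron-poor enone alone; the new oxirane centre need not be controlled because it later becomes a planar radical.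

Step 5
Reactants: 10 (5S,6R)-6-(3-hydroxypropyl)-2,6-dimethyl-5-(2-methyloxiran-2-yl)cyclohex-2-en-1-one
Product: 11 (5S,6R)-2,6-dimethyl-5-(2-methyloxiran-2-yl)-6-(3-oxopropyl)cyclohex-2-en-1-one (both oxirane epimers)
Conditions: Dess–Martin periodinane, pyridine, CH2Cl2, 0 °C → rt
Reagents that add atoms: none
Why: Dess–Martin oxidation of the primary alcohol stops at the aldehyde and, buffered with pyridine, should leave the acid-sensitive 2,2-disubstituted oxirane intact.

Step 6
Reactants: 11 (5S,6R)-2,6-dimethyl-5-(2-methyloxiran-2-yl)-6-(3-oxopropyl)cyclohex-2-en-1-one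
Product: 12 (3R,4S,5R,10R)-3,18-dihydroxy-11,12,13,14,15,16-hexanorlabd-7-en-9-one
Conditions: Cp2TiCl2 (2.5 equiv), Zn dust, THF, rt; slow addition of 11; then 1 M HCl
Reagents that add atoms: none
Why: Cp2TiCl (trivalent titanium, formed from Cp2TiCl2 and Zn) transfers one electron to the oxirane, which opens at its more substituted C–O bond to the tertiary β-titanoxy radical at C4; this radical adds to the aldehyde carbon C3 and a second Cp2TiCl captures the oxygen as a titanium alkoxide, so the addition cannot revert, the closest known reaction type being the titanocene-mediated epoxide–carbonyl radical cyclisation. Ring A is closed in the 6-exo-trig mode onto the C=O group. The C4 centre should be set in a chair transition state, fixed by the existing C5 and C10 centres, in which the bulky titanoxymethyl group lies equatorial and the methyl group axial beside the axial C10 methyl, and the C3 centre by the titanium-bound aldehyde oxygen also lying equatorial; both oxirane epimers converge because they give the same planar radical. The step needs selectivity for the oxirane over the enone and the aliphatic aldehyde, which the weak reducing power of Cp2TiCl toward non-aromatic carbonyl groups should provide, and it needs ring closure to outrun reduction of the radical, which the slow capture of a hindered tertiary radical by Cp2TiCl favours. Acidic work-up releases the 1,3-diol.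

Step 7
Reactants: 12 (3R,4S,5R,10R)-3,18-dihydroxy-11,12,13,14,15,16-hexanorlabd-7-en-9-one
Product: 14 3-O-triethylsilyl 18-O-tert-butyldiphenylsilyl diether of 12, via 18-O-silyl monoether 13 (not isolated)
Conditions: TBDPSCl, imidazole, DMF, 0 °C → rt; then TESCl, rt
Reagents that add atoms: tert-butyl(chloro)diphenylsilane, CC(C)(C)[Si](Cl)(c1ccccc1)c1ccccc1; chlorotriethylsilane, CC[Si](Cl)(CC)CC
Why: Silyl ether formation in order of steric accessibility, the bulky chlorosilane taking only the primary C18 hydroxyl before the smaller one caps the secondary C3 hydroxyl, which gives two silyl ethers that can later be removed one after the other.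

Step 8
Reactants: 14 3-O-triethylsilyl 18-O-tert-butyldiphenylsilyl diether of 12
Product: 16 9-(triethylsilyloxy)-8-ene silyl enol ether (7,8-dihydro), via lithium enolate 15 (not isolated)
Conditions: Li[HB(sBu)3], THF, −78 °C; then TESCl, Et3N, −78 → 0 °C
Reagents that add atoms: chlorotriethylsilane, CC[Si](Cl)(CC)CC
Why: Conjugate (1,4) hydride reduction of the β-unsubstituted, carbonyl-hindered enone by the bulky borohydride gives the C8=C9 enolate regiospecifically, and O-silylation traps it as the silyl enol ether.

Step 9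
Reactants: 16 9-(triethylsilyloxy)-8-ene silyl enol ether
Product: 17 8-(triethylsilyloxy)-9-ketone (8S; C8 oxygen anti to C20)
Conditions: mCPBA, NaHCO3, CH2Cl2, −20 → 0 °C
Reagents that add atoms: 3-chloroperoxybenzoic acid, OOC(=O)c1cccc(Cl)c1
Why: Rubottom oxidation, in which the peracid should epoxidise the enol ether on the face anti to the axial C10 methyl and ring opening with 1,4-silyl shift gives the α-silyloxy ketone, so that C8 receives its oxygen on the required face with C17 syn to C20.

Step 10
Reactants: 17 8-(triethylsilyloxy)-9-ketone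
Product: 18 9-alcohol (hydroxyl expected equatorial)
Conditions: LiAlH4, THF, 0 °C
Reagents that add atoms: none
Why: Hydride reduction of the hindered ketone by a small, strong donor, expected on the face anti to the two flanking axial methyl groups; the C9 configuration is immaterial because this centre becomes a radical in step 12.

Step 11
Reactants: 18 9-alcohol
Product: 19 9-O-(phenoxythiocarbonyl) derivative
Conditions: PhOC(S)Cl, pyridine, DMAP (cat.), CH2Cl2, rt → 40 °C
Reagents that add atoms: O-phenyl carbonochloridothioate, S=C(Cl)Oc1ccccc1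
Why: Thioacylation of the secondary alcohol through the acylpyridinium species gives a Barton–McCombie-type radical precursor without generating an alkoxide that could pull the silyl group over from the neighbouring tertiary oxygen.

Step 12
Reactants: 19 9-O-(phenoxythiocarbonyl) derivative; 20 but-3-en-2-one
Product: 21 3,8-bis(triethylsilyloxy)-18-(tert-butyldiphenylsilyloxy)-14,15-dinorlabdan-13-one (C9 side chain anti to C20)
Conditions: Bu3SnH (syringe pump), AIBN (cat.), but-3-en-2-one (excess), benzene, 80 °C
Reagents that add atoms: but-3-en-2-one, CC(=O)C=C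
Why: Giese reaction, in which the stannyl radical attacks sulfur, the C9–O bond fragments and the nucleophilic secondary C9 radical adds to the enone terminus before hydrogen-atom transfer closes the chain; the C9–C11 bond should form along the axial trajectory anti to the axial methyl groups on both neighbours (C8 and C10), which places the chain cis to the C8 oxygen and leaves H-9 syn to C20.

Step 13
Reactants: 21 14,15-dinorlabdan-13-one
Product: 23 13(16)-en-13-yl trifluoromethanesulfonate, via lithium enolate 22 (not isolated)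
Conditions: LiN(iPr)2, THF, −78 °C; then PhNTf2, −78 → 0 °C
Reagents that add atoms: N-phenylbis(trifluoromethanesulfonimide), O=S(=O)(N(c1ccccc1)S(=O)(=O)C(F)(F)F)C(F)(F)F
Why: Kinetic deprotonation of the methyl ketone on its methyl side by the hindered amide base at low temperature, followed by O-triflation of the terminal enolate (enol triflate synthesis from a kinetic enolate).

Step 14
Reactants: 23 13(16)-en-13-yl trifluoromethanesulfonate; 24 tributyl(vinyl)stannane
Product: 25 3,8-bis(triethylsilyloxy)-18-(tert-butyldiphenylsilyloxy)labda-13(16),14-diene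
Conditions: Pd(PPh3)4 (cat.), LiCl, THF, 65 °C
Reagents that add atoms: tributyl(vinyl)stannane, C=C[Sn](CCCC)(CCCC)CCCC
Why: Stille coupling of the alkenyl triflate with the vinylstannane (chloride-assisted) joins two sp2 carbons and should give the 2-substituted buta-1,3-diene without touching the silyl ethers.

Step 15
Reactants: 25 3,8-bis(triethylsilyloxy)-18-(tert-butyldiphenylsilyloxy)labda-13(16),14-diene
Product: 26 18-(tert-butyldiphenylsilyloxy)labda-13(16),14-diene-3,8-diol
Conditions: HF·pyridine, pyridine, THF, 0 °C → rt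
Reagents that add atoms: none
Why: Selective desilylation under buffered fluoride conditions, in which the two triethylsilyl ethers are cleaved much faster than the primary tert-butyldiphenylsilyl ether, so that the C3 hydroxyl is freed while C18–O stays blocked.

Step 16
Reactants: 26 18-(tert-butyldiphenylsilyloxy)labda-13(16),14-diene-3,8-diol; 27 acetic anhydride
Product: 28 3-acetate of 26
Conditions: Ac2O, pyridine, DMAP (cat.), CH2Cl2, 0 °C → rt
Reagents that add atoms: acetic anhydride, CC(=O)OC(C)=O
Why: DMAP-catalysed acylation esterifies the secondary C3 hydroxyl, whereas the tertiary C8 hydroxyl is too hindered to react under these mild conditions.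

Step 17
Reactants: 28 3-acetate of 26
Product: 29 (3R,4S,5S,8S,9R,10R)-8,18-dihydroxylabda-13(16),14-dien-3-yl acetate (target)
Conditions: Bu4NF, AcOH (1:1), THF, rt
Reagents that add atoms: none
Why: Fluoride-induced desilylation of the primary silyl ether, buffered with acetic acid so that the C3 acetate should neither hydrolyse nor migrate to the liberated C18 hydroxyl.

Compound list
1 | (S)-carvone, (5S)-2-methyl-5-(prop-1-en-2-yl)cyclohex-2-en-1-one | CC1=CC[C@@H](CC1=O)C(C)=C | starting material
2 | iodomethane | CI | starting material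
3 | lithium dienolate of 1 (C6 deprotonated, C5 unchanged) | [Li+].[O-]C1=C[C@@H](C(C)=C)CC=C1C | intermediate
4 | (5S)-2,6-dimethyl-5-(prop-1-en-2-yl)cyclohex-2-en-1-one, mixture of C6 epimers | CC1=CC[C@@H](C(C)C1=O)C(C)=C | intermediate
5 | allyl bromide (3-bromoprop-1-ene) | C=CCBr | starting material
6 | lithium enolate of 4 (C6 deprotonated, C5 unchanged) | [Li+].[O-]C1=C(C)[C@@H](C(C)=C)CC=C1C | intermediate
7 | (5R,6R)-2,6-dimethyl-5-(prop-1-en-2-yl)-6-(prop-2-en-1-yl)cyclohex-2-en-1-one; allyl trans, methyl cis to isopropenyl | O=C1[C@](C)(CC=C)[C@@H](C(C)=C)CC=C1C | intermediate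
8 | bis(3-methylbutan-2-yl)borane adduct at the allyl terminus of 7 | O=C1[C@](C)(CCCB(C(C)C(C)C)C(C)C(C)C)[C@@H](C(C)=C)CC=C1C | intermediate
9 | (5R,6R)-6-(3-hydroxypropyl)-2,6-dimethyl-5-(prop-1-en-2-yl)cyclohex-2-en-1-one | O=C1[C@](C)(CCCO)[C@@H](C(C)=C)CC=C1C | intermediate
10 | (5S,6R)-6-(3-hydroxypropyl)-2,6-dimethyl-5-(2-methyloxiran-2-yl)cyclohex-2-en-1-one; the (2R)-oxirane epimer is drawn, the (2S) epimer is also present | O=C1[C@](C)(CCCO)[C@@H]([C@]2(C)CO2)CC=C1C | intermediate
11 | (5S,6R)-2,6-dimethyl-5-(2-methyloxiran-2-yl)-6-(3-oxopropyl)cyclohex-2-en-1-one; the (2R)-oxirane epimer is drawn, the (2S) epimer is also present and converges | O=C1[C@](C)(CCC=O)[C@@H]([C@]2(C)CO2)CC=C1C | intermediate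
12 | (3R,4S,5R,10R)-3,18-dihydroxy-11,12,13,14,15,16-hexanorlabd-7-en-9-one: trans-fused 3-hydroxy-4-(hydroxymethyl)-4,8,10-trimethyl-octal-7-en-9-one; 3-OH and CH2OH equatorial, C19 axial and syn to C20, H-5 anti to C20 | O=C1[C@]2(C)CC[C@@H](O)[C@](C)(CO)[C@H]2CC=C1C | intermediate
13 | 18-O-(tert-butyldiphenylsilyl) ether of 12 | O=C1[C@]2(C)CC[C@@H](O)[C@](C)(CO[Si](c3ccccc3)(c3ccccc3)C(C)(C)C)[C@H]2CC=C1C | intermediate
14 | 3-O-triethylsilyl 18-O-(tert-butyldiphenylsilyl) diether of 12 | O=C1[C@]2(C)CC[C@@H](O[Si](CC)(CC)CC)[C@](C)(CO[Si](c3ccccc3)(c3ccccc3)C(C)(C)C)[C@H]2CC=C1C | intermediate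
15 | lithium 8-en-9-olate from 14 (C7 now CH2; C3, C4, C5, C10 as in 12) | [Li+].[O-]C1[C@]2(C)CC[C@@H](O[Si](CC)(CC)CC)[C@](C)(CO[Si](c3ccccc3)(c3ccccc3)C(C)(C)C)[C@H]2CCC=1C | intermediate
16 | 9-(triethylsilyloxy)-8-ene silyl enol ether (C3, C4, C5, C10 as in 12) | CC[Si](CC)(CC)OC1[C@]2(C)CC[C@@H](O[Si](CC)(CC)CC)[C@](C)(CO[Si](c3ccccc3)(c3ccccc3)C(C)(C)C)[C@H]2CCC=1C | intermediate
17 | 3,8-bis(triethylsilyloxy)-18-(tert-butyldiphenylsilyloxy)-11,12,13,14,15,16-hexanorlabdan-9-one; 8S, C8–O anti to C20, C17 syn to C20 | O=C1[C@]2(C)CC[C@@H](O[Si](CC)(CC)CC)[C@](C)(CO[Si](c3ccccc3)(c3ccccc3)C(C)(C)C)[C@H]2CC[C@]1(C)O[Si](CC)(CC)CC | intermediate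
18 | 9-alcohol of 17 (9-OH equatorial and syn to C20 expected; either epimer serves) | O[C@H]1[C@]2(C)CC[C@@H](O[Si](CC)(CC)CC)[C@](C)(CO[Si](c3ccccc3)(c3ccccc3)C(C)(C)C)[C@H]2CC[C@]1(C)O[Si](CC)(CC)CC | intermediate
19 | 9-O-(phenoxythiocarbonyl) derivative of 18 | S=C(Oc4ccccc4)O[C@H]1[C@]2(C)CC[C@@H](O[Si](CC)(CC)CC)[C@](C)(CO[Si](c3ccccc3)(c3ccccc3)C(C)(C)C)[C@H]2CC[C@]1(C)O[Si](CC)(CC)CC | intermediate
20 | but-3-en-2-one | CC(=O)C=C | starting material
21 | 3,8-bis(triethylsilyloxy)-18-(tert-butyldiphenylsilyloxy)-14,15-dinorlabdan-13-one; C9 chain anti to C20 and cis to the C8 oxygen; all six ring stereocentres as in 29 | CC(=O)CC[C@@H]1[C@]2(C)CC[C@@H](O[Si](CC)(CC)CC)[C@](C)(CO[Si](c3ccccc3)(c3ccccc3)C(C)(C)C)[C@H]2CC[C@]1(C)O[Si](CC)(CC)CC | intermediate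
22 | lithium 13(16)-en-13-olate of 21 | [Li+].C=C([O-])CC[C@@H]1[C@]2(C)CC[C@@H](O[Si](CC)(CC)CC)[C@](C)(CO[Si](c3ccccc3)(c3ccccc3)C(C)(C)C)[C@H]2CC[C@]1(C)O[Si](CC)(CC)CC | intermediate
23 | 13(16)-en-13-yl trifluoromethanesulfonate of 21 | C=C(OS(=O)(=O)C(F)(F)F)CC[C@@H]1[C@]2(C)CC[C@@H](O[Si](CC)(CC)CC)[C@](C)(CO[Si](c3ccccc3)(c3ccccc3)C(C)(C)C)[C@H]2CC[C@]1(C)O[Si](CC)(CC)CC | intermediate
24 | tributyl(vinyl)stannane | C=C[Sn](CCCC)(CCCC)CCCC | starting material
25 | 3,8-bis(triethylsilyloxy)-18-(tert-butyldiphenylsilyloxy)labda-13(16),14-diene (stereocentres as in 29) | C=CC(=C)CC[C@@H]1[C@]2(C)CC[C@@H](O[Si](CC)(CC)CC)[C@](C)(CO[Si](c3ccccc3)(c3ccccc3)C(C)(C)C)[C@H]2CC[C@]1(C)O[Si](CC)(CC)CC | intermediate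
26 | 18-(tert-butyldiphenylsilyloxy)labda-13(16),14-diene-3,8-diol (stereocentres as in 29) | C=CC(=C)CC[C@@H]1[C@]2(C)CC[C@@H](O)[C@](C)(CO[Si](c3ccccc3)(c3ccccc3)C(C)(C)C)[C@H]2CC[C@]1(C)O | intermediate
27 | acetic anhydride | CC(=O)OC(C)=O | starting material
28 | 3-acetate of 26 | C=CC(=C)CC[C@@H]1[C@]2(C)CC[C@@H](OC(C)=O)[C@](C)(CO[Si](c3ccccc3)(c3ccccc3)C(C)(C)C)[C@H]2CC[C@]1(C)O | intermediate
29 | (3R,4S,5S,8S,9R,10R)-8,18-dihydroxylabda-13(16),14-dien-3-yl acetate: trans-decalin; 3-OAc equatorial; CH2OH equatorial and C19 axial on C4; 8-OH and the C9 side chain both anti to C20; C17 syn to C20 | C=CC(=C)CC[C@@H]1[C@]2(C)CC[C@@H](OC(C)=O)[C@](C)(CO)[C@H]2CC[C@]1(C)O | target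

Total step count: 17. Longest linear sequence: 17 steps (1 → 29).

Steps most likely to fail

1. Step 6. The tertiary C4 radical may be reduced or lose a β-hydrogen (giving an allylic alcohol) before it reaches the aldehyde, or ring closure may proceed with poor control at C3 and C4. The fallback forms the same C3–C4 bond by an intramolecular nitrile oxide–alkene cycloaddition. It sets out from alcohol 9. Dess–Martin oxidation gives the keto aldehyde F1. Hydroxylamine hydrochloride and pyridine convert only the aldehyde (the hindered enone carbonyl should not condense) into the aldoxime F2. Aqueous NaOCl in CH2Cl2 generates the nitrile oxide, which adds across the isopropenyl group to give the ring-fused isoxazoline F3; the CH2–O arm must lie near the plane of the C3=N bond and therefore ends equatorial, with the methyl group axial. Mo(CO)6 in wet acetonitrile cleaves the N–O bond and hydrolyses the imine to the hydroxy diketone F4. NaBH4 in MeOH at −20 °C, which should prefer the saturated C3 ketone over the hindered enone and attack axially, gives the equatorial alcohol. This is diol 12, where the route is rejoined.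

2. Step 12. Hydrogen-atom transfer from the stannane to the hindered C9 radical may outpace its addition to the enone (plain deoxygenation), or the adduct radical may add further enone. The fallback introduces the chain by radical allylation, which uses no hydrogen donor, and builds the diene by enyne metathesis. It sets out from thionocarbonate 19. Allyltributylstannane and AIBN in benzene at 80 °C (Keck allylation) give the C9-allyl compound F5, with the same axial approach anti to the flanking methyl groups. 9-BBN followed by NaBO3·4H2O gives the primary alcohol F6. Dess–Martin oxidation gives the aldehyde F7. Dimethyl (1-diazo-2-oxopropyl)phosphonate with K2CO3 in MeOH (Ohira–Bestmann homologation) gives the terminal alkyne F8. Cross enyne metathesis with ethylene (second-generation Grubbs catalyst, RuCl2(=CHPh)(PCy3)(H2IMes), toluene, 80 °C) turns the alkyne into the 2-substituted butadiene. This is diene 25, where the route is rejoined.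

3. Step 11. Acylation of the C9 hydroxyl, which is flanked by two fully substituted carbons, may stall, or the silyl group may wander from O8 to O9 during a forced reaction. The fallback generates the radical by photoredox decarboxylation of an oxalate, which is installed with a much more reactive acylating agent. It sets out from alcohol 18. Methyl chlorooxoacetate with Et3N and DMAP in CH2Cl2 gives the methyl oxalate F9. One equivalent of aqueous CsOH in THF gives the cesium oxalate F10. Irradiation with blue light in the presence of Ir[dF(CF3)ppy]2(dtbbpy)PF6, but-3-en-2-one 20 and water (DME/DMF, 60 °C) expels two molecules of CO2 and adds the same C9 radical to the enone (redox-neutral Giese coupling). This gives ketone 21, where the route is rejoined; steps 11 and 12 are both replaced.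

Further compounds
F1 | step 6 | (5R,6R)-2,6-dimethyl-6-(3-oxopropyl)-5-(prop-1-en-2-yl)cyclohex-2-en-1-one | O=C1[C@](C)(CCC=O)[C@@H](C(C)=C)CC=C1C
F2 | step 6 | aldoxime of F1 | O=C1[C@](C)(CCC=NO)[C@@H](C(C)=C)CC=C1C
F3 | step 6 | ring-A-fused isoxazoline (C3=N–O–C18, C19 axial) of the octal-7-en-9-one | O=C1[C@]2(C)CCC3=NOC[C@]3(C)[C@H]2CC=C1C
F4 | step 6 | 18-hydroxy-11,12,13,14,15,16-hexanorlabd-7-ene-3,9-dione | O=C1[C@]2(C)CCC(=O)[C@](C)(CO)[C@H]2CC=C1C
F5 | step 12 | 9-allyl-3,8-bis(triethylsilyloxy)-18-(tert-butyldiphenylsilyloxy) decalin (allyl anti to C20) | C=CC[C@@H]1[C@]2(C)CC[C@@H](O[Si](CC)(CC)CC)[C@](C)(CO[Si](c3ccccc3)(c3ccccc3)C(C)(C)C)[C@H]2CC[C@]1(C)O[Si](CC)(CC)CC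
F6 | step 12 | 9-(3-hydroxypropyl) analogue of F5 | OCCC[C@@H]1[C@]2(C)CC[C@@H](O[Si](CC)(CC)CC)[C@](C)(CO[Si](c3ccccc3)(c3ccccc3)C(C)(C)C)[C@H]2CC[C@]1(C)O[Si](CC)(CC)CC
F7 | step 12 | 9-(3-oxopropyl) analogue of F5 | O=CCC[C@@H]1[C@]2(C)CC[C@@H](O[Si](CC)(CC)CC)[C@](C)(CO[Si](c3ccccc3)(c3ccccc3)C(C)(C)C)[C@H]2CC[C@]1(C)O[Si](CC)(CC)CC
F8 | step 12 | 9-(but-3-yn-1-yl) analogue of F5 | C#CCC[C@@H]1[C@]2(C)CC[C@@H](O[Si](CC)(CC)CC)[C@](C)(CO[Si](c3ccccc3)(c3ccccc3)C(C)(C)C)[C@H]2CC[C@]1(C)O[Si](CC)(CC)CC
F9 | step 11 | methyl oxalate of alcohol 18 | COC(=O)C(=O)O[C@H]1[C@]2(C)CC[C@@H](O[Si](CC)(CC)CC)[C@](C)(CO[Si](c3ccccc3)(c3ccccc3)C(C)(C)C)[C@H]2CC[C@]1(C)O[Si](CC)(CC)CC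
F10 | step 11 | cesium oxalate of alcohol 18 | [Cs+].[O-]C(=O)C(=O)O[C@H]1[C@]2(C)CC[C@@H](O[Si](CC)(CC)CC)[C@](C)(CO[Si](c3ccccc3)(c3ccccc3)C(C)(C)C)[C@H]2CC[C@]1(C)O[Si](CC)(CC)CC
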